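Ring B carries three adjacent groups, the C2' oxygen, the C1' carboxyl and the C6' pentyl chain. This pattern is the imprint of a nucleophile and an electrophile adding across a C1'–C6' aryne that the C2' oxygen polarises. Both ring B carbon–carbon bonds are therefore cut together. In the forward direction pentylmagnesium bromide frees the aryne from an ortho-fluoro aryl iodide and adds at C6', and CO2 then captures the C1' arylmagnesium, all on the preformed depside. The precursor is the 2-hydroxy-4-methoxy-6-propylbenzoate (ring A) of 3-(benzyloxy)-5-fluoro-4-iodophenol; its iodine is set by directed metalation and its ester bond is formed last.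

Key step: step 10

Remark: unprimed locants belong to ring A (C1 carries the ester carbonyl C7) and primed ones to ring B (C1' carries CO2H, C4' the ester oxygen); the target has no stereocentre; fluoride loss from the 2-fluoroarylmagnesium species is assumed to set in between 0 and 35 °C in THF containing LiCl, and the warming profile is to be fixed on quenched aliquots.

Step 1
Reactants: 1 divarinol (5-propylbenzene-1,3-diol)
Product: 3 2,4-dihydroxy-6-propylbenzaldehyde, via iminium chloride 2 (not isolated)
Conditions: POCl3, DMF, 0 → 25 °C; then ice–water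
Reagents that add atoms: N,N-dimethylformamide, CN(C)C=O; water, O
Why: Vilsmeier–Haack formylation of a 5-alkylresorcinol attacks the ring carbon para to one hydroxyl and ortho to the other, next to the propyl chain, in preference to the crowded carbon between the two hydroxyls, and water then hydrolyses iminium salt 2 to aldehyde 3.

Step 2
Reactants: 3 2,4-dihydroxy-6-propylbenzaldehyde
Product: 4 2-hydroxy-4-methoxy-6-propylbenzaldehyde
Conditions: MeI (1.05 equiv), K2CO3 (1.0 equiv), acetone, 25 → 50 °C
Reagents that add atoms: iodomethane, CI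
Why: Williamson ether synthesis with about one equivalent of MeI should stop at the 4-OH, because the 2-OH is locked in a hydrogen bond to the aldehyde oxygen and is therefore harder to deprotonate and to alkylate.

Step 3
Reactants: 4 2-hydroxy-4-methoxy-6-propylbenzaldehyde
Product: 5 2-hydroxy-4-methoxy-6-propylbenzoic acid (ring A acid)
Conditions: NaClO2, NaH2PO4, 2-methylbut-2-ene (large excess), t-BuOH–THF–H2O, 0 → 25 °C
Reagents that add atoms: NaClO2 (sodium chlorite), [Na+].[O-]Cl=O
Why: Pinnick oxidation turns the aldehyde into the acid under buffered, mild conditions that leave phenol, ether and alkyl chain alone, while the large excess of 2-methylbut-2-ene intercepts HOCl before it can chlorinate the electron-rich ring.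

Step 4
Reactants: 6 5-fluororesorcinol (5-fluorobenzene-1,3-diol)
Product: 7 3-(benzyloxy)-5-fluorophenol
Conditions: BnBr (0.5 equiv relative to 6), K2CO3, DMF, 25 °C
Reagents that add atoms: benzyl bromide, BrCc1ccccc1
Why: Williamson ether synthesis on a symmetrical diol raises no question of site, the twofold excess of 6 holds back the second alkylation, and 7 is separated from the neutral dibenzyl ether and from water-soluble 6 by extraction.

Step 5
Reactants: 7 3-(benzyloxy)-5-fluorophenol
Product: 8 [3-(benzyloxy)-5-fluorophenoxy]tri(propan-2-yl)silane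
Conditions: iPr3SiCl, imidazole, DMF, 25 °C
Reagents that add atoms: chlorotri(propan-2-yl)silane, CC(C)[Si](Cl)(C(C)C)C(C)C
Why: Imidazole-promoted silylation of the phenol gives a base-stable ether whose bulk screens C3' and C5', the two ring positions beside C4'-O, in the metalation that follows.

Step 6
Reactants: 8 [3-(benzyloxy)-5-fluorophenoxy]tri(propan-2-yl)silane
Product: 10 [3-(benzyloxy)-5-fluoro-4-iodophenoxy]tri(propan-2-yl)silane, via aryllithium 9 (not isolated)
Conditions: LiN(iPr)2 (1.2 equiv), THF, −78 °C; transfer into I2, THF, −78 °C; aq Na2S2O3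
Reagents that add atoms: iodine (I2), [I][I]
Why: Directed ortho-metalation followed by iodine quench: the C1' hydrogen is the most acidic on the ring because it lies between fluorine and the lithium-binding benzyloxy oxygen, C3' and C5' are screened by the silyl group, the amide base spares the benzylic CH2, and aryllithium 9 holds its fluoride at −78 °C until it meets iodine.

Step 7
Reactants: 10 [3-(benzyloxy)-5-fluoro-4-iodophenoxy]tri(propan-2-yl)silane
Product: 11 3-(benzyloxy)-5-fluoro-4-iodophenol
Conditions: Bu4NF, AcOH, THF, 0 °C
Reagents that add atoms: none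
Why: Fluoride-induced desilylation is driven by the strong Si–F bond and, buffered by AcOH, leaves aryl iodide, aryl fluoride and benzyl ether untouched.

Step 8
Reactants: 5 2-hydroxy-4-methoxy-6-propylbenzoic acid; 11 3-(benzyloxy)-5-fluoro-4-iodophenol
Product: 13 3-(benzyloxy)-5-fluoro-4-iodophenyl 2-hydroxy-4-methoxy-6-propylbenzoate, via aroyl trifluoroacetate 12 (not isolated)
Conditions: (CF3CO)2O, toluene, 0 → 25 °C
Reagents that add atoms: none
Why: Mixed-anhydride esterification, the usual way to join depside halves: the anhydride reagent converts 5 into aroyl trifluoroacetate 12, whose electron-rich, acylium-like aroyl group passes to the single phenol of 11, so that no choice between hydroxyl groups arises and the hydrogen-bonded 2-OH of 5 stays free.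

Step 9
Reactants: 14 1-bromopentane
Product: 15 pentylmagnesium bromide (titrated THF solution containing LiCl)
Conditions: Mg turnings, LiCl, THF, 25–35 °C
Reagents that add atoms: magnesium, [Mg]
Why: Grignard reagent formation by insertion of magnesium into a primary alkyl bromide is routine, and LiCl keeps the reagent monomeric, soluble in THF and more active in halogen–magnesium exchange.

Step 10
Reactants: 13 3-(benzyloxy)-5-fluoro-4-iodophenyl 2-hydroxy-4-methoxy-6-propylbenzoate; 15 pentylmagnesium bromide; 16 carbon dioxide
Product: 20 2-(benzyloxy)-4-[(2-hydroxy-4-methoxy-6-propylbenzoyl)oxy]-6-pentylbenzoic acid, via fluoroaryl Grignard 17 (not isolated), via aryne 18 (not isolated), via pentylated aryl Grignard 19 (not isolated)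
Conditions: 13 added to 15 (4.5 equiv, LiCl), THF, −78 → −40 °C, 1 h; then → 25 °C (35 °C at most); −20 °C, dry CO2; 1 M HCl
Reagents that add atoms: none
Why: One equivalent of 15 converts the ring A phenol into its magnesium phenoxide and a second one carries out iodine–magnesium exchange at C1', fast because the carbanion sits between fluorine and oxygen, to give 17; on warming, 17 expels fluoride (taken up by magnesium and by Li+ from LiCl) and becomes the C1'–C6' aryne 18. A third equivalent adds its pentyl group to C6' (carbomagnesiation) to give arylmagnesium 19, and CO2, small enough to enter between the two ortho groups, carboxylates C1'. The closest known reactions are the addition of alkyl organometallics to 3-alkoxyarynes with a CO2 quench, which gives 6-alkylsalicylic acids, and the aryne relay that turns 2,6-dihaloarylmagnesium halides into m-terphenyls. Two carbon–carbon bonds form, no ring is closed and no stereocentre arises. Site selectivity (pentyl at C6', not C1') rests on the sigma-withdrawing C2' benzyloxy group, which bends the aryne so that C6' is the electrophilic end and places the developing carbanion at C1' beside oxygen; the more remote C4' acyloxy group opposes this only weakly. Chemoselectivity (depside ester kept) rests on C7 being walled in by the C6 propyl and C2 O–Mg groups, enriched by the phenoxide, and attached to a ring B that bears a C–Mg bond in 17 and 19 and is thus a poor leaving group, so that only the short-lived 18 is an ordinary aryl ester.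

Step 11
Reactants: 20 2-(benzyloxy)-4-[(2-hydroxy-4-methoxy-6-propylbenzoyl)oxy]-6-pentylbenzoic acid
Product: 21 stenosporic acid
Conditions: H2 (1 atm), 10% Pd/C, EtOAc, 25 °C
Reagents that add atoms: none
Why: Catalytic hydrogenolysis cleaves only the benzylic C–O bond, since aryl ester, carboxylic acid, phenol and methyl ether are inert to H2 over Pd/C at room temperature, and the neutral, cold conditions avoid decarboxylation of the salicylic acid unit.

Compound list
1 | divarinol (5-propylbenzene-1,3-diol) | CCCc1cc(O)cc(O)c1 | starting material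
2 | [(2,4-dihydroxy-6-propylphenyl)methylidene]dimethyliminium chloride | CCCc1cc(O)cc(O)c1C=[N+](C)C.[Cl-] | intermediate (not isolated)
3 | 2,4-dihydroxy-6-propylbenzaldehyde | CCCc1cc(O)cc(O)c1C=O | intermediate
4 | 2-hydroxy-4-methoxy-6-propylbenzaldehyde | CCCc1cc(OC)cc(O)c1C=O | intermediate
5 | 2-hydroxy-4-methoxy-6-propylbenzoic acid | CCCc1cc(OC)cc(O)c1C(=O)O | intermediate
6 | 5-fluororesorcinol (5-fluorobenzene-1,3-diol) | Oc1cc(O)cc(F)c1 | starting material
7 | 3-(benzyloxy)-5-fluorophenol | Oc1cc(F)cc(OCc2ccccc2)c1 | intermediate
8 | [3-(benzyloxy)-5-fluorophenoxy]tri(propan-2-yl)silane | CC(C)[Si](Oc1cc(F)cc(OCc2ccccc2)c1)(C(C)C)C(C)C | intermediate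
9 | (2-(benzyloxy)-6-fluoro-4-{[tri(propan-2-yl)silyl]oxy}phenyl)lithium | [Li]c1c(F)cc(O[Si](C(C)C)(C(C)C)C(C)C)cc1OCc1ccccc1 | intermediate (not isolated)
10 | [3-(benzyloxy)-5-fluoro-4-iodophenoxy]tri(propan-2-yl)silane | Ic1c(F)cc(O[Si](C(C)C)(C(C)C)C(C)C)cc1OCc1ccccc1 | intermediate
11 | 3-(benzyloxy)-5-fluoro-4-iodophenol | Ic1c(F)cc(O)cc1OCc1ccccc1 | intermediate
12 | 2-hydroxy-4-methoxy-6-propylbenzoic trifluoroacetic anhydride | CCCc1cc(OC)cc(O)c1C(=O)OC(=O)C(F)(F)F | intermediate (not isolated)
13 | 3-(benzyloxy)-5-fluoro-4-iodophenyl 2-hydroxy-4-methoxy-6-propylbenzoate | Ic1c(F)cc(OC(=O)c2c(O)cc(OC)cc2CCC)cc1OCc1ccccc1 | intermediate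
14 | 1-bromopentane | CCCCCBr | starting material
15 | pentylmagnesium bromide | CCCCC[Mg]Br | intermediate
16 | carbon dioxide | O=C=O | starting material
17 | 3-(benzyloxy)-4-(bromomagnesio)-5-fluorophenyl 2-[(bromomagnesio)oxy]-4-methoxy-6-propylbenzoate | CCCc1cc(OC)cc(O[Mg]Br)c1C(=O)Oc1cc(F)c([Mg]Br)c(OCc2ccccc2)c1 | intermediate (not isolated)
18 | 3-(benzyloxy)-4,5-didehydrophenyl 2-[(bromomagnesio)oxy]-4-methoxy-6-propylbenzoate (C1'–C6' aryne) | CCCc1cc(OC)cc(O[Mg]Br)c1C(=O)OC1=CC#CC(OCc2ccccc2)=C1 | intermediate (not isolated)
19 | 3-(benzyloxy)-4-(bromomagnesio)-5-pentylphenyl 2-[(bromomagnesio)oxy]-4-methoxy-6-propylbenzoate | CCCCCc1cc(OC(=O)c2c(O[Mg]Br)cc(OC)cc2CCC)cc(OCc2ccccc2)c1[Mg]Br | intermediate (not isolated)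
20 | 2-(benzyloxy)-4-[(2-hydroxy-4-methoxy-6-propylbenzoyl)oxy]-6-pentylbenzoic acid | CCCCCc1cc(OC(=O)c2c(O)cc(OC)cc2CCC)cc(OCc2ccccc2)c1C(=O)O | intermediate
21 | stenosporic acid, 2-hydroxy-4-[(2-hydroxy-4-methoxy-6-propylbenzoyl)oxy]-6-pentylbenzoic acid | CCCCCc1cc(OC(=O)c2c(O)cc(OC)cc2CCC)cc(O)c1C(=O)O | target

Total step count: 11. Longest linear sequence: 7 steps (steps 4, 5, 6, 7, 8, 10 and 11, from 6).

Steps most likely to fail

1. Step 10. Three things may go wrong.
- The excess Grignard reagent may attack C7 by acyl substitution during the warm phase that fluoride loss demands.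
- Fluoride loss itself may be sluggish.
- Hydride may pass from the pentyl chain to the aryne in place of carbon–carbon bond formation.

Fallback, from 10 back to 21: the aryne sequence is moved ahead of the esterification, so that no ester is present while the Grignard reagent is warm. Silyl ether 10 is treated with 15 (3 equiv, THF, −40 → 45 °C) and then with 16 to give 2-(benzyloxy)-6-pentyl-4-{[tri(propan-2-yl)silyl]oxy}benzoic acid F1. BnBr and KHCO3 in DMF then give benzyl 2-(benzyloxy)-6-pentyl-4-{[tri(propan-2-yl)silyl]oxy}benzoate F2. Bu4NF with AcOH frees benzyl 2-(benzyloxy)-4-hydroxy-6-pentylbenzoate F3. Acid 5 is joined to it with (CF3CO)2O in toluene to give benzyl 2-(benzyloxy)-4-[(2-hydroxy-4-methoxy-6-propylbenzoyl)oxy]-6-pentylbenzoate F4. Hydrogenolysis of both benzyl groups (H2, Pd/C, EtOAc) gives 21.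

2. Step 6. Four things may go wrong.
- Metalation may occur at the benzylic CH2, with Wittig rearrangement following.
- Metalation may occur at C5'.
- LiF may be lost before the quench.
- Iodine may migrate by halogen–metal scrambling when aryllithium and product meet.

Fallback, from 6 back to 13: iodine is brought in by electrophilic aromatic substitution and the two oxygens are told apart afterwards. N-Iodosuccinimide in MeCN at 0 °C should iodinate 6 para to one hydroxyl and next to fluorine to give 5-fluoro-4-iodobenzene-1,3-diol F5. Acid 5 with (CF3CO)2O in toluene should acylate the unhindered hydroxyl para to iodine to give 3-fluoro-5-hydroxy-4-iodophenyl 2-hydroxy-4-methoxy-6-propylbenzoate F6. BnBr and K2CO3 in acetone then alkylate the remaining ring B hydroxyl, the ring A hydroxyl being held by its hydrogen bond to the C7 carbonyl, and give 13. This path is shorter but depends on two site selections, which is why it is kept in reserve.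

3. Step 3. Chlorine species may chlorinate the ring if they escape the scavenger, or the free phenol may be degraded oxidatively.

Fallback, from 1 back to 5: the carboxyl carbon is introduced at the acid oxidation level, so that no aldehyde has to be oxidised. Carboxylation of 1 with MeOMgOCO2Me in DMF at 120 °C (a Kolbe–Schmitt-type reaction) gives 2,4-dihydroxy-6-propylbenzoic acid F7. MeI (2.1 equiv) and K2CO3 in acetone methylate the carboxyl group and the 4-OH, but not the chelated 2-OH, to give methyl 2-hydroxy-4-methoxy-6-propylbenzoate F8. Saponification (KOH, aqueous DMSO, 80 °C, then cold HCl) gives 5.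

Further compounds
F1 | step 10 | 2-(benzyloxy)-6-pentyl-4-{[tri(propan-2-yl)silyl]oxy}benzoic acid | CCCCCc1cc(O[Si](C(C)C)(C(C)C)C(C)C)cc(OCc2ccccc2)c1C(=O)O
F2 | step 10 | benzyl 2-(benzyloxy)-6-pentyl-4-{[tri(propan-2-yl)silyl]oxy}benzoate | CCCCCc1cc(O[Si](C(C)C)(C(C)C)C(C)C)cc(OCc2ccccc2)c1C(=O)OCc1ccccc1
F3 | step 10 | benzyl 2-(benzyloxy)-4-hydroxy-6-pentylbenzoate | CCCCCc1cc(O)cc(OCc2ccccc2)c1C(=O)OCc1ccccc1
F4 | step 10 | benzyl 2-(benzyloxy)-4-[(2-hydroxy-4-methoxy-6-propylbenzoyl)oxy]-6-pentylbenzoate | CCCCCc1cc(OC(=O)c2c(O)cc(OC)cc2CCC)cc(OCc2ccccc2)c1C(=O)OCc1ccccc1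
F5 | step 6 | 5-fluoro-4-iodobenzene-1,3-diol | Ic1c(O)cc(O)cc1F
F6 | step 6 | 3-fluoro-5-hydroxy-4-iodophenyl 2-hydroxy-4-methoxy-6-propylbenzoate | Ic1c(F)cc(OC(=O)c2c(O)cc(OC)cc2CCC)cc1O
F7 | step 3 | 2,4-dihydroxy-6-propylbenzoic acid | CCCc1cc(O)cc(O)c1C(=O)O
F8 | step 3 | methyl 2-hydroxy-4-methoxy-6-propylbenzoate | CCCc1cc(OC)cc(O)c1C(=O)OC
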